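**Plan**
- Target: 8α-hydroxylabda-13(16),14-dien-19-yl (Z)-p-coumarate, (4S,5R,8R,9R,10S) in labdane numbering. The enabling feature is ring A: the quaternary C4 (CH3 and the C19H2–O arm) sits next to the methine C5 with C19 cis to the C6 arm. This is the 1,2-cis pattern of an endo 2-methylacrolein adduct of an E-diene, and C5–C6–C7–C8(CH3)(O)–C9 is the carbon chain of (R)-linalool.
- Retrosynthetic cuts, in order: the cinnamate C=C and the C19–O acyl bond; C12–C13 (diene unit); C9–C10 (ring B); C9=C11 (ester arm); C4–C5 and C2–C3 (ring A).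
- Forward: linalool becomes an E-dienyl silyl ether; ring A closes by [4+2] addition of methacrolein; cross-metathesis adds the acrylate arm; ring B closes by radical 6-exo addition of C10 to C9; C12 is reduced, iodinated and coupled with a butadienyl Grignard reagent; the C19 alcohol is acylated and olefinated to the Z-coumarate; fluoride removes both silyl groups.
- Stereochemistry: C8 comes from (R)-linalool; C4 and C5 from the catalyst-controlled endo cycloaddition; C10 and C9 from the chair-like radical closure under control of C4, C5 and C8; the Z alkene from the trifluoroethyl phosphonate olefination.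

Key step: step 4

Remark: labdane numbering is used throughout, and every bicyclic compound below has the (4S,5R,8R,9R,10S) configuration (trans-decalin, 4β-C19, 5α-H, 8β-CH3/8α-O, 9β side chain, 10β-CH3). Bis(2,2,2-trifluoroethyl)phosphonoacetic acid and stabilised chloroprene solution are assumed to be purchasable.

**Step 1**
Reactants: 1 (R)-linalool
Product: 2 triethyl{[(3R)-3,7-dimethylocta-1,6-dien-3-yl]oxy}silane
Conditions: Et3SiOSO2CF3, 2,6-lutidine, CH2Cl2, −78 → 0 °C
Reagents that add atoms: triethylsilyl trifluoromethanesulfonate, CC[Si](CC)(CC)OS(=O)(=O)C(F)(F)F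
Why: A silyl triflate with a hindered pyridine base silylates tertiary alcohols cleanly (silyl ether protection), and the triethylsilyl ether should last until the final fluoride treatment while keeping the C8 oxygen from closing onto C12 once that carbon carries a leaving group.

**Step 2**
Reactants: 2 silyl ether
Product: 4 (2E,6R)-2,6-dimethyl-6-(triethylsilyloxy)octa-2,7-dienal, via allylic alcohol 3 (not isolated)
Conditions: SeO2 (cat.), t-BuOOH, salicylic acid (cat.), CH2Cl2, rt; then MnO2, CH2Cl2, rt
Reagents that add atoms: tert-butyl hydroperoxide, CC(C)(C)OO (the oxygen atom, passed on by SeO2, O=[Se]=O)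
Why: Selenium dioxide allylic oxidation (ene reaction, then [2,3]-sigmatropic shift) attacks the trisubstituted alkene selectively at its E-methyl group, and MnO2 takes the allylic alcohol fraction on to the E-enal without touching the vinyl group or the silyl ether.

**Step 3**
Reactants: 4 enal
Product: 5 triethyl{[(3R,6E)-3,7-dimethylnona-1,6,8-trien-3-yl]oxy}silane
Conditions: Ph3PCH3Br, KOt-Bu, THF, 0 °C
Reagents that add atoms: methyltriphenylphosphonium bromide, C[P+](c1ccccc1)(c1ccccc1)c1ccccc1.[Br-]
Why: Wittig methylenation with the non-stabilised ylide adds 1,2 to the enal and keeps the trisubstituted alkene geometry, giving the E-1,3-diene the cycloaddition needs.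

**Step 4**
Reactants: 5 triene silyl ether; 6 methacrolein
Product: 7 (1S,2R)-1,3-dimethyl-2-[(3R)-3-methyl-3-(triethylsilyloxy)pent-4-en-1-yl]cyclohex-3-ene-1-carbaldehyde
Conditions: (S)-oxazaborolidinium triflimide [C24H25BNO]+[N(SO2CF3)2]− (20 mol %), made from (S)-tetrahydro-1-(2-methylphenyl)-3,3-diphenyl-1H,3H-pyrrolo[1,2-c][1,3,2]oxazaborole and HN(SO2CF3)2; threefold excess of 6; CH2Cl2, −78 → −40 °C
Reagents that add atoms: none
Why: The cationic boron Lewis acid binds the formyl oxygen of 6, lowers its LUMO and lets the diene of 5 add in a concerted, asynchronous [4+2] in which C2–C3 (unsubstituted diene terminus to the enal CH2) runs ahead of C4–C5; the closest known reaction type is the oxazaborolidinium-catalysed Diels–Alder reaction of 2-substituted acroleins with acyclic dienes. Ring A closes in this one intermolecular cycloaddition, both ring bonds forming suprafacially on each partner. C4 is set by the catalyst, which holds the s-trans enal against one of its phenyl groups and is expected to leave open only the Re face of the α-carbon, the face that leads to the (S) configuration at C4. C5 follows from the E geometry of the diene together with the endo position of the formyl group, which puts C19 cis to the C6 arm. The step needs ortho regiochemistry, endo selectivity and face selectivity: the first should come from the terminal alkyl substituent and from the unhindered CH2 terminus taking the leading bond, the second from the formyl group in an open-chain diene that has no bridge to push it exo, and the third from the catalyst alone, since the remote C8 centre cannot bias the diene faces. The vinyl group and the tertiary silyl ether should stay untouched at low temperature because the Lewis acid is held by the aldehyde.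

**Step 5**
Reactants: 7 aldehyde; 8 methyl acrylate
Product: 9 methyl (2E,4R)-6-[(1R,6S)-6-formyl-2,6-dimethylcyclohex-2-en-1-yl]-4-methyl-4-(triethylsilyloxy)hex-2-enoate
Conditions: second-generation Hoveyda–Grubbs catalyst RuCl2(H2IMes)(=CH-C6H4-2-O-i-Pr) (H2IMes = 1,3-dimesitylimidazolidin-2-ylidene, 5–10 mol %), excess 8, CH2Cl2, 40 °C
Reagents that add atoms: none
Why: Olefin cross-metathesis between the monosubstituted vinyl group and the electron-poor acrylate, which homodimerises only slowly, should give the E-enoate, while the trisubstituted ring alkene is too hindered to enter the catalytic cycle.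

**Step 6**
Reactants: 9 enoate
Product: 10 methyl 19-oxo-8α-(triethylsilyloxy)-13,14,15,16-tetranorlabdan-12-oate
Conditions: Fe(acac)3 (0.5 equiv), PhSiH3, EtOH/HOCH2CH2OH, 60 °C
Reagents that add atoms: none
Why: Hydrogen-atom transfer from an iron hydride to the electron-rich ring alkene gives the tertiary C10 radical, which closes ring B 6-exo onto the enoate β-carbon C9 (Giese-type radical conjugate addition) before the α-ester radical is reduced and protonated by ethanol; attack on the α face of C10, away from the axial C19 formyl group, through a chair with the enoate arm equatorial should give the trans ring fusion with 10β-CH3 and the 9β side chain, with C4, C5 and C8 as the controlling centres.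

**Step 7**
Reactants: 10 ester aldehyde
Product: 11 8α-(triethylsilyloxy)-13,14,15,16-tetranorlabdane-12,19-diol
Conditions: LiAlH4, THF, 0 °C
Reagents that add atoms: none
Why: Hydride reduction with LiAlH4 takes the methyl ester and the neopentyl aldehyde to the two primary alcohols in one operation and leaves the tertiary silyl ether alone.

**Step 8**
Reactants: 11 diol
Product: 12 12-iodo-8α-(triethylsilyloxy)-13,14,15,16-tetranorlabdan-19-ol
Conditions: I2 (1.1 equiv), PPh3, imidazole, CH2Cl2, 0 °C
Reagents that add atoms: iodine, II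
Why: Appel-type iodination goes by SN2 displacement of an alkoxyphosphonium ion, which is fast at the unhindered C12 carbinol and blocked at the neopentyl, axial C19 carbinol, so one equivalent should iodinate C12 only.

**Step 9**
Reactants: 12 iodide; 13 chloroprene
Product: 15 8α-(triethylsilyloxy)labda-13(16),14-dien-19-ol, via buta-1,3-dien-2-ylmagnesium chloride 14 (not isolated)
Conditions: 13, Mg, ZnCl2 (cat.), THF, 50 °C; then 12, Li2CuCl4 (5 mol %), THF, −10 °C → rt (3 equiv of 14)
Reagents that add atoms: none
Why: Copper-catalysed cross-coupling of a Grignard reagent with a primary alkyl iodide (Kochi-type coupling), a known route to 2-alkylbuta-1,3-dienes from the chloroprene Grignard reagent, joins C12 to C13; one extra equivalent of the reagent is spent on the free C19 hydroxyl.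

**Step 10**
Reactants: 15 dienol; 16 bis(trifluoroethyl) phosphonoacetic acid
Product: 17 8α-(triethylsilyloxy)labda-13(16),14-dien-19-yl 2-[bis(2,2,2-trifluoroethoxy)phosphoryl]acetate
Conditions: DCC, DMAP (cat.), CH2Cl2, 0 °C → rt
Reagents that add atoms: none
Why: Carbodiimide esterification (Steglich type) of a phosphonoacetic acid runs through a very reactive ketene-like acylating species, which is what the hindered neopentyl C19 alcohol needs, and no other hydroxyl group is free.

**Step 11**
Reactants: 17 phosphonoacetate; 18 para-(tert-butyldimethylsilyloxy)benzaldehyde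
Product: 19 8α-(triethylsilyloxy)labda-13(16),14-dien-19-yl (2Z)-3-[4-(tert-butyldimethylsilyloxy)phenyl]prop-2-enoate
Conditions: KN(SiMe3)2, 18-crown-6, THF, −78 °C, dim light
Reagents that add atoms: none
Why: Still–Gennari variant of the Horner–Wadsworth–Emmons olefination: with the electron-poor bis(trifluoroethyl) phosphonate and a dissociated potassium counter-ion the adduct collapses under kinetic control, so the aryl aldehyde should give the Z-enoate.

**Step 12**
Reactants: 19 bis-silyl ether
Product: 20 8α-hydroxylabda-13(16),14-dien-19-yl (2Z)-3-(4-hydroxyphenyl)prop-2-enoate (CNP0197278.1)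
Conditions: Bu4NF, AcOH (1:1), THF, 0 °C → rt, dark
Reagents that add atoms: none
Why: Fluoride cleaves the aryl and the tertiary alkyl silyl ether (silyl ether deprotection), and the acetic acid buffer keeps the phenol protonated, so the Z-enoate, the neopentyl ester and the diene should survive.

**Compound list**
1 | (R)-linalool, (3R)-3,7-dimethylocta-1,6-dien-3-ol | C=C[C@](C)(O)CCC=C(C)C | starting material
2 | triethyl{[(3R)-3,7-dimethylocta-1,6-dien-3-yl]oxy}silane | C=C[C@](C)(O[Si](CC)(CC)CC)CCC=C(C)C | intermediate
3 | (2E,6R)-2,6-dimethyl-6-(triethylsilyloxy)octa-2,7-dien-1-ol | C=C[C@](C)(O[Si](CC)(CC)CC)CC/C=C(\C)CO | intermediate (not isolated)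
4 | (2E,6R)-2,6-dimethyl-6-(triethylsilyloxy)octa-2,7-dienal | C=C[C@](C)(O[Si](CC)(CC)CC)CC/C=C(\C)C=O | intermediate
5 | triethyl{[(3R,6E)-3,7-dimethylnona-1,6,8-trien-3-yl]oxy}silane | C=C/C(C)=C/CC[C@@](C)(O[Si](CC)(CC)CC)C=C | intermediate
6 | methacrolein (2-methylprop-2-enal) | CC(=C)C=O | starting material
7 | (1S,2R)-1,3-dimethyl-2-[(3R)-3-methyl-3-(triethylsilyloxy)pent-4-en-1-yl]cyclohex-3-ene-1-carbaldehyde | CC1=CCC[C@](C)(C=O)[C@@H]1CC[C@@](C)(O[Si](CC)(CC)CC)C=C | intermediate
8 | methyl acrylate | C=CC(=O)OC | starting material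
9 | methyl (2E,4R)-6-[(1R,6S)-6-formyl-2,6-dimethylcyclohex-2-en-1-yl]-4-methyl-4-(triethylsilyloxy)hex-2-enoate | CC1=CCC[C@](C)(C=O)[C@@H]1CC[C@@](C)(O[Si](CC)(CC)CC)/C=C/C(=O)OC | intermediate
10 | methyl 19-oxo-8α-(triethylsilyloxy)-13,14,15,16-tetranorlabdan-12-oate | COC(=O)C[C@@H]1[C@@]2(C)CCC[C@](C)(C=O)[C@@H]2CC[C@@]1(C)O[Si](CC)(CC)CC | intermediate
11 | 8α-(triethylsilyloxy)-13,14,15,16-tetranorlabdane-12,19-diol | OCC[C@@H]1[C@@]2(C)CCC[C@](C)(CO)[C@@H]2CC[C@@]1(C)O[Si](CC)(CC)CC | intermediate
12 | 12-iodo-8α-(triethylsilyloxy)-13,14,15,16-tetranorlabdan-19-ol | ICC[C@@H]1[C@@]2(C)CCC[C@](C)(CO)[C@@H]2CC[C@@]1(C)O[Si](CC)(CC)CC | intermediate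
13 | chloroprene (2-chlorobuta-1,3-diene) | C=CC(Cl)=C | starting material
14 | buta-1,3-dien-2-ylmagnesium chloride | C=CC(=C)[Mg]Cl | intermediate (not isolated)
15 | 8α-(triethylsilyloxy)labda-13(16),14-dien-19-ol | C=CC(=C)CC[C@@H]1[C@@]2(C)CCC[C@](C)(CO)[C@@H]2CC[C@@]1(C)O[Si](CC)(CC)CC | intermediate
16 | 2-[bis(2,2,2-trifluoroethoxy)phosphoryl]acetic acid | OC(=O)CP(=O)(OCC(F)(F)F)OCC(F)(F)F | starting material
17 | 8α-(triethylsilyloxy)labda-13(16),14-dien-19-yl 2-[bis(2,2,2-trifluoroethoxy)phosphoryl]acetate | C=CC(=C)CC[C@@H]1[C@@]2(C)CCC[C@](C)(COC(=O)CP(=O)(OCC(F)(F)F)OCC(F)(F)F)[C@@H]2CC[C@@]1(C)O[Si](CC)(CC)CC | intermediate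
18 | 4-(tert-butyldimethylsilyloxy)benzaldehyde | O=Cc1ccc(O[Si](C)(C)C(C)(C)C)cc1 | starting material
19 | 8α-(triethylsilyloxy)labda-13(16),14-dien-19-yl (2Z)-3-[4-(tert-butyldimethylsilyloxy)phenyl]prop-2-enoate | C=CC(=C)CC[C@@H]1[C@@]2(C)CCC[C@](C)(COC(=O)/C=C\c3ccc(O[Si](C)(C)C(C)(C)C)cc3)[C@@H]2CC[C@@]1(C)O[Si](CC)(CC)CC | intermediate
20 | 8α-hydroxylabda-13(16),14-dien-19-yl (2Z)-3-(4-hydroxyphenyl)prop-2-enoate, (4S,5R,8R,9R,10S) | C=CC(=C)CC[C@@H]1[C@@]2(C)CCC[C@](C)(COC(=O)/C=C\c3ccc(O)cc3)[C@@H]2CC[C@@]1(C)O | target

**Step count**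
Total steps: 12. Longest linear sequence: 12 steps, from (R)-linalool 1 to 20.

**Steps most likely to fail**

Step 4. The internal methyl group of the diene may divert part of the cycloaddition into the other regioisomer, the catalyst may discriminate the enal faces incompletely with this 1,2-disubstituted diene, or the Lewis acid may ionise the tertiary allylic silyl ether. The fallback builds the quaternary carbon in two stages under auxiliary control and sets out from triene 5. Cycloaddition with (4R)-3-acryloyl-4-benzyloxazolidin-2-one (from (R)-4-benzyloxazolidin-2-one and acryloyl chloride) under Et2AlCl in CH2Cl2 at −78 °C uses a chelated, strongly endo-selective dienophile whose open face is fixed by the benzyl group and which, lacking the α-methyl group, bonds more easily to the substituted diene terminus. It would give the endo imide adduct (4R)-4-benzyl-3-{(1S,2S)-3-methyl-2-[(3R)-3-methyl-3-(triethylsilyloxy)pent-4-en-1-yl]cyclohex-3-ene-1-carbonyl}oxazolidin-2-one F1. MeOMgBr in MeOH/THF would exchange the auxiliary for the methyl ester F2. LiN(i-Pr)2 and then MeI in THF at −78 °C would methylate the ester enolate anti to the neighbouring C5 arm and give the quaternary methyl ester F3. LiAlH4 would reduce it to the neopentyl alcohol F4, and Dess–Martin periodinane would bring the sequence back to aldehyde 7.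

Step 6. The tertiary C10 radical may be quenched by a second hydrogen-atom transfer, or the enoate may be reduced, before the 6-exo closure reaches the β-carbon that is flanked by the silyloxy-bearing quaternary C8; closure through the β face of C10 would give the cis ring fusion. The fallback changes the activating group of the acceptor to an aldehyde, a smaller and faster radical trap, and sets out from aldehyde 7. Cross-metathesis with crotonaldehyde (RuCl2(H2IMes)(=CH-C6H4-2-O-i-Pr), CH2Cl2, 40 °C) would give the enal (2E,4R)-6-[(1R,6S)-6-formyl-2,6-dimethylcyclohex-2-en-1-yl]-4-methyl-4-(triethylsilyloxy)hex-2-enal F5. Fe(acac)3 and PhSiH3 in ethanol would close ring B to the dialdehyde 8α-(triethylsilyloxy)-13,14,15,16-tetranorlabdane-12,19-dial F6. NaBH4 in methanol would then reduce both formyl groups and rejoin the route at diol 11.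

Step 5. The ruthenium carbene may fail to engage the vinyl group on the fully substituted, silyloxy-bearing carbon, so that methyl acrylate only dimerises. The fallback runs the metathesis on the free tertiary allylic alcohol, a much more willing olefin class, and sets out from aldehyde 7. Bu4NF in THF would give the carbinol (1S,2R)-2-[(3R)-3-hydroxy-3-methylpent-4-en-1-yl]-1,3-dimethylcyclohex-3-ene-1-carbaldehyde F7. Cross-metathesis with 8 under the same ruthenium catalyst would give the hydroxy enoate methyl (2E,4R)-6-[(1R,6S)-6-formyl-2,6-dimethylcyclohex-2-en-1-yl]-4-hydroxy-4-methylhex-2-enoate F8. Et3SiOSO2CF3 and 2,6-lutidine would then restore the silyl ether and return enoate 9.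

**Further compounds**
F1 | step 4 | (4R)-4-benzyl-3-{(1S,2S)-3-methyl-2-[(3R)-3-methyl-3-(triethylsilyloxy)pent-4-en-1-yl]cyclohex-3-ene-1-carbonyl}oxazolidin-2-one | CC1=CCC[C@H](C(=O)N2[C@H](Cc3ccccc3)COC2=O)[C@@H]1CC[C@@](C)(O[Si](CC)(CC)CC)C=C
F2 | step 4 | methyl (1S,2S)-3-methyl-2-[(3R)-3-methyl-3-(triethylsilyloxy)pent-4-en-1-yl]cyclohex-3-ene-1-carboxylate | CC1=CCC[C@H](C(=O)OC)[C@@H]1CC[C@@](C)(O[Si](CC)(CC)CC)C=C
F3 | step 4 | methyl (1S,2R)-1,3-dimethyl-2-[(3R)-3-methyl-3-(triethylsilyloxy)pent-4-en-1-yl]cyclohex-3-ene-1-carboxylate | CC1=CCC[C@](C)(C(=O)OC)[C@@H]1CC[C@@](C)(O[Si](CC)(CC)CC)C=C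
F4 | step 4 | {(1S,2R)-1,3-dimethyl-2-[(3R)-3-methyl-3-(triethylsilyloxy)pent-4-en-1-yl]cyclohex-3-en-1-yl}methanol | CC1=CCC[C@](C)(CO)[C@@H]1CC[C@@](C)(O[Si](CC)(CC)CC)C=C
F5 | step 6 | (2E,4R)-6-[(1R,6S)-6-formyl-2,6-dimethylcyclohex-2-en-1-yl]-4-methyl-4-(triethylsilyloxy)hex-2-enal | CC1=CCC[C@](C)(C=O)[C@@H]1CC[C@@](C)(O[Si](CC)(CC)CC)/C=C/C=O
F6 | step 6 | 8α-(triethylsilyloxy)-13,14,15,16-tetranorlabdane-12,19-dial | O=CC[C@@H]1[C@@]2(C)CCC[C@](C)(C=O)[C@@H]2CC[C@@]1(C)O[Si](CC)(CC)CC
F7 | step 5 | (1S,2R)-2-[(3R)-3-hydroxy-3-methylpent-4-en-1-yl]-1,3-dimethylcyclohex-3-ene-1-carbaldehyde | CC1=CCC[C@](C)(C=O)[C@@H]1CC[C@@](C)(O)C=C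
F8 | step 5 | methyl (2E,4R)-6-[(1R,6S)-6-formyl-2,6-dimethylcyclohex-2-en-1-yl]-4-hydroxy-4-methylhex-2-enoate | CC1=CCC[C@](C)(C=O)[C@@H]1CC[C@@](C)(O)/C=C/C(=O)OC
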